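**Retrosynthetic overview**
- Last step: one Lewis-acid dealkylation removes three benzyl ethers and the chelated C5 methyl ether of a fully protected biflavone; the C7 methyl ether stays.
- Key disconnection: the C6–O–C4' diaryl ether, made by CuI-catalysed Ullmann coupling of a 6-hydroxyflavone (7-O-methylscutellarein-type half) with a 4'-iodoflavone (apigenin-type half).
- Each flavone: pyranone ring C closed by I2/DMSO oxidative cyclisation of a 2'-hydroxychalcone obtained by Claisen–Schmidt condensation.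
- The ring A ketone of the methoxylated half comes from Friedel–Crafts acetylation of symmetric 2,6-dimethoxyhydroquinone.
- Ring order: ring C of the hydroxyflavone and ring C of the iodoflavone in two parallel branches, then the ether link; no ring is formed after the coupling.

Assumption: the target has no stereocentre and no stereogenic axis (it is achiral), so no enantiocontrol is needed; chalcone E-geometry is the only stereo element in the route, and the five numbered starting materials are taken as catalogue compounds.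

**Route**

Step 1
Reactants: 1 2,6-dimethoxybenzene-1,4-diol
Product: 2 1-(3,6-dihydroxy-2,4-dimethoxyphenyl)ethan-1-one
Conditions: AcOH, BF3·OEt2 (3 equiv), 90 °C; then H2O
Reagents that add atoms: acetic acid CC(=O)O
Why: BF3-promoted Friedel–Crafts acylation (any O-acetate undergoes Fries shift); the two free ring positions of symmetric 1 are equivalent, so a single ketone forms, and its chelation with the ortho OH deactivates the ring toward a second acylation.

Step 2
Reactants: 2 1-(3,6-dihydroxy-2,4-dimethoxyphenyl)ethan-1-one; 3 4-(benzyloxy)benzaldehyde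
Product: 4 (E)-3-[4-(benzyloxy)phenyl]-1-(3,6-dihydroxy-2,4-dimethoxyphenyl)prop-2-en-1-one
Conditions: KOH (50% aq, 10 equiv), EtOH, Ar, rt, 36 h; then cold 1 M HCl
Reagents that add atoms: none
Why: Claisen–Schmidt condensation, in which the methyl ketone enolate of 2 adds to non-enolisable aldehyde 3 and E1cB loss of water gives the thermodynamically favoured E-enone, with argon protecting the hydroquinone-type phenoxide from air oxidation.

Step 3
Reactants: 4 (E)-3-[4-(benzyloxy)phenyl]-1-(3,6-dihydroxy-2,4-dimethoxyphenyl)prop-2-en-1-one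
Product: 6 2-[4-(benzyloxy)phenyl]-6-hydroxy-5,7-dimethoxy-4H-chromen-4-one, via flavanone 5 (not isolated)
Conditions: I2 (10 mol%), DMSO, 120 °C, 3 h
Reagents that add atoms: none
Why: I2/DMSO oxidative cyclisation, in which only the 2'-OH can add to the enone in a six-membered ring (oxa-Michael) to give flavanone 5, which is iodinated at C3 and loses HI while DMSO turns HI back into I2, so the C2 stereocentre of 5 is erased and the other OH ends up as the free 6-OH.

Step 4
Reactants: 7 1-[2,4-bis(benzyloxy)-6-hydroxyphenyl]ethan-1-one; 8 4-iodobenzaldehyde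
Product: 9 (E)-1-[2,4-bis(benzyloxy)-6-hydroxyphenyl]-3-(4-iodophenyl)prop-2-en-1-one
Conditions: KOH (50% aq, 6 equiv), EtOH/THF, rt, 24 h; then 1 M HCl
Reagents that add atoms: none
Why: Claisen–Schmidt condensation followed by E1cB dehydration gives the E-chalcone, with the benzyl ethers and the aryl iodide inert to hydroxide at room temperature.

Step 5
Reactants: 9 (E)-1-[2,4-bis(benzyloxy)-6-hydroxyphenyl]-3-(4-iodophenyl)prop-2-en-1-one
Product: 11 5,7-bis(benzyloxy)-2-(4-iodophenyl)-4H-chromen-4-one, via iodoflavanone 10 (not isolated)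
Conditions: I2 (10 mol%), DMSO, 130 °C, 2 h
Reagents that add atoms: none
Why: The same I2/DMSO oxidative cyclisation (oxa-Michael closure to flavanone 10, then iodination and dehydroiodination), to which the benzyl ethers and the aryl C–I bond are inert.

Step 6
Reactants: 6 2-[4-(benzyloxy)phenyl]-6-hydroxy-5,7-dimethoxy-4H-chromen-4-one; 11 5,7-bis(benzyloxy)-2-(4-iodophenyl)-4H-chromen-4-one
Product: 12 2-[4-(benzyloxy)phenyl]-6-{4-[5,7-bis(benzyloxy)-4-oxo-4H-chromen-2-yl]phenoxy}-5,7-dimethoxy-4H-chromen-4-one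
Conditions: CuI (10 mol%), picolinic acid (20 mol%), K3PO4 (2 equiv), DMSO, Ar, 90 °C, 24 h
Reagents that add atoms: none
Why: Ullmann-type C–O coupling, in which the picolinate-ligated copper phenoxide of 6 couples with the electron-poor aryl iodide 11 under a ligand system that tolerates di-ortho-substituted phenols, and 6 carries the only free OH so there is no regiochemical issue.

Step 7
Reactants: 12 2-[4-(benzyloxy)phenyl]-6-{4-[5,7-bis(benzyloxy)-4-oxo-4H-chromen-2-yl]phenoxy}-5,7-dimethoxy-4H-chromen-4-one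
Product: 13 isocryptomerin (6-[4-(5,7-dihydroxy-4-oxo-4H-chromen-2-yl)phenoxy]-5-hydroxy-2-(4-hydroxyphenyl)-7-methoxy-4H-chromen-4-one)
Conditions: BCl3 (1 M in CH2Cl2, 10 equiv), pentamethylbenzene (9 equiv), CH2Cl2, −78 °C to 0 °C; then H2O
Reagents that add atoms: none
Why: Lewis-acid ether cleavage, in which BCl3 removes the three benzyl groups at low temperature (benzyl cations trapped by pentamethylbenzene in a Friedel–Crafts sense, sparing the phloroglucinol ring) and on warming cleaves the C5 methyl ether through its six-membered chelate with the C4 carbonyl, whereas the unchelated C7 methyl ether and the diaryl ether are not attacked; no stereocentre exists to be set or scrambled.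

**Compound list**
1 | 2,6-dimethoxybenzene-1,4-diol | COc1cc(O)cc(OC)c1O | starting material
2 | 1-(3,6-dihydroxy-2,4-dimethoxyphenyl)ethan-1-one | CC(=O)c1c(O)cc(OC)c(O)c1OC | intermediate
3 | 4-(benzyloxy)benzaldehyde | O=Cc1ccc(OCc2ccccc2)cc1 | starting material
4 | (E)-3-[4-(benzyloxy)phenyl]-1-(3,6-dihydroxy-2,4-dimethoxyphenyl)prop-2-en-1-one | COc1cc(O)c(C(=O)/C=C/c2ccc(OCc3ccccc3)cc2)c(OC)c1O | intermediate
5 | racemic 2-[4-(benzyloxy)phenyl]-6-hydroxy-5,7-dimethoxy-2,3-dihydro-4H-chromen-4-one (not isolated) | COc1cc2OC(c3ccc(OCc4ccccc4)cc3)CC(=O)c2c(OC)c1O | intermediate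
6 | 2-[4-(benzyloxy)phenyl]-6-hydroxy-5,7-dimethoxy-4H-chromen-4-one | COc1cc2oc(-c3ccc(OCc4ccccc4)cc3)cc(=O)c2c(OC)c1O | intermediate
7 | 1-[2,4-bis(benzyloxy)-6-hydroxyphenyl]ethan-1-one | CC(=O)c1c(O)cc(OCc2ccccc2)cc1OCc1ccccc1 | starting material
8 | 4-iodobenzaldehyde | O=Cc1ccc(I)cc1 | starting material
9 | (E)-1-[2,4-bis(benzyloxy)-6-hydroxyphenyl]-3-(4-iodophenyl)prop-2-en-1-one | O=C(/C=C/c1ccc(I)cc1)c1c(O)cc(OCc2ccccc2)cc1OCc1ccccc1 | intermediate
10 | racemic 5,7-bis(benzyloxy)-2-(4-iodophenyl)-2,3-dihydro-4H-chromen-4-one (not isolated) | O=C1CC(c2ccc(I)cc2)Oc2cc(OCc3ccccc3)cc(OCc3ccccc3)c21 | intermediate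
11 | 5,7-bis(benzyloxy)-2-(4-iodophenyl)-4H-chromen-4-one | O=c1cc(-c2ccc(I)cc2)oc2cc(OCc3ccccc3)cc(OCc3ccccc3)c12 | intermediate
12 | 2-[4-(benzyloxy)phenyl]-6-{4-[5,7-bis(benzyloxy)-4-oxo-4H-chromen-2-yl]phenoxy}-5,7-dimethoxy-4H-chromen-4-one | COc1cc2oc(-c3ccc(OCc4ccccc4)cc3)cc(=O)c2c(OC)c1Oc1ccc(-c2cc(=O)c3c(OCc4ccccc4)cc(OCc4ccccc4)cc3o2)cc1 | intermediate
13 | isocryptomerin | COc1cc2oc(-c3ccc(O)cc3)cc(=O)c2c(O)c1Oc1ccc(-c2cc(=O)c3c(O)cc(O)cc3o2)cc1 | target

**Totals**
Total step count: 7. Longest linear sequence: 5 steps (steps 1, 2, 3, 6, 7).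

**Steps most likely to fail**

Step 6 (Ullmann etherification of the di-ortho-methoxylated phenol with a poorly soluble iodoflavone). The fallback builds the apigenin-type half on the ether instead of coupling two finished flavones; it sets out from 6 and comes back to the route at 12. Phenol 6 is arylated by SNAr with 4-fluorobenzaldehyde (K2CO3, DMF, 110 °C) to give 4-({2-[4-(benzyloxy)phenyl]-5,7-dimethoxy-4-oxo-4H-chromen-6-yl}oxy)benzaldehyde F1. Claisen–Schmidt condensation of this aldehyde with ketone 7 (KOH, EtOH/THF, rt) gives (E)-1-[2,4-bis(benzyloxy)-6-hydroxyphenyl]-3-[4-({2-[4-(benzyloxy)phenyl]-5,7-dimethoxy-4-oxo-4H-chromen-6-yl}oxy)phenyl]prop-2-en-1-one F2. I2 (10 mol%) in DMSO at 130 °C then closes the second pyranone through racemic 5,7-bis(benzyloxy)-2-[4-({2-[4-(benzyloxy)phenyl]-5,7-dimethoxy-4-oxo-4H-chromen-6-yl}oxy)phenyl]-2,3-dihydro-4H-chromen-4-one F3 (not isolated) to give 12.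

Step 7 (one-pot BCl3 removal of three benzyl groups and one methyl group; risks are incomplete debenzylation, C-benzylation and loss of the C7 methyl). The fallback separates the two events; it sets out from 12 and comes back at 13. Hydrogenolysis (H2 at 1 atm, Pd/C with 10% palladium on carbon, THF/MeOH, rt) gives 6-[4-(5,7-dihydroxy-4-oxo-4H-chromen-2-yl)phenoxy]-2-(4-hydroxyphenyl)-5,7-dimethoxy-4H-chromen-4-one F4. Chelation-controlled demethylation of the C5 methyl ether alone (AlCl3 in excess, MeCN, 60 °C, then dilute HCl) then gives 13.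

Step 3 (I2/DMSO on a chalcone with a free hydroquinone-type OH; risks are oxidation to a quinone or partial loss of the C5 methyl). The fallback avoids the chalcone and any oxidant by a Baker–Venkataraman sequence; it sets out from 2 and comes back at 6. Ketone 2 is acylated on both OH groups with 4-(benzyloxy)benzoyl chloride (2.2 equiv, pyridine, 0 °C to rt) to give 2-acetyl-3,5-dimethoxy-1,4-phenylene bis[4-(benzyloxy)benzoate] F5. KOH in pyridine at 50 °C moves the ortho aroyl group to carbon, giving 3-{3-[4-(benzyloxy)phenyl]-3-oxopropanoyl}-4-hydroxy-2,6-dimethoxyphenyl 4-(benzyloxy)benzoate F6. Cyclodehydration (catalytic p-TsOH, toluene, 90 °C) gives 2-[4-(benzyloxy)phenyl]-5,7-dimethoxy-4-oxo-4H-chromen-6-yl 4-(benzyloxy)benzoate F7, and methanolysis of the remaining aryl ester (K2CO3, MeOH/THF, rt) gives 6.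

**Further compounds**
F1 | step 6 | 4-({2-[4-(benzyloxy)phenyl]-5,7-dimethoxy-4-oxo-4H-chromen-6-yl}oxy)benzaldehyde | COc1cc2oc(-c3ccc(OCc4ccccc4)cc3)cc(=O)c2c(OC)c1Oc1ccc(C=O)cc1
F2 | step 6 | (E)-1-[2,4-bis(benzyloxy)-6-hydroxyphenyl]-3-[4-({2-[4-(benzyloxy)phenyl]-5,7-dimethoxy-4-oxo-4H-chromen-6-yl}oxy)phenyl]prop-2-en-1-one | COc1cc2oc(-c3ccc(OCc4ccccc4)cc3)cc(=O)c2c(OC)c1Oc1ccc(/C=C/C(=O)c2c(O)cc(OCc3ccccc3)cc2OCc2ccccc2)cc1
F3 | step 6 | racemic 5,7-bis(benzyloxy)-2-[4-({2-[4-(benzyloxy)phenyl]-5,7-dimethoxy-4-oxo-4H-chromen-6-yl}oxy)phenyl]-2,3-dihydro-4H-chromen-4-one | COc1cc2oc(-c3ccc(OCc4ccccc4)cc3)cc(=O)c2c(OC)c1Oc1ccc(C2CC(=O)c3c(OCc4ccccc4)cc(OCc4ccccc4)cc3O2)cc1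
F4 | step 7 | 6-[4-(5,7-dihydroxy-4-oxo-4H-chromen-2-yl)phenoxy]-2-(4-hydroxyphenyl)-5,7-dimethoxy-4H-chromen-4-one | COc1cc2oc(-c3ccc(O)cc3)cc(=O)c2c(OC)c1Oc1ccc(-c2cc(=O)c3c(O)cc(O)cc3o2)cc1
F5 | step 3 | 2-acetyl-3,5-dimethoxy-1,4-phenylene bis[4-(benzyloxy)benzoate] | CC(=O)c1c(OC(=O)c2ccc(OCc3ccccc3)cc2)cc(OC)c(OC(=O)c2ccc(OCc3ccccc3)cc2)c1OC
F6 | step 3 | 3-{3-[4-(benzyloxy)phenyl]-3-oxopropanoyl}-4-hydroxy-2,6-dimethoxyphenyl 4-(benzyloxy)benzoate | O=C(CC(=O)c1ccc(OCc2ccccc2)cc1)c1c(O)cc(OC)c(OC(=O)c2ccc(OCc3ccccc3)cc2)c1OC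
F7 | step 3 | 2-[4-(benzyloxy)phenyl]-5,7-dimethoxy-4-oxo-4H-chromen-6-yl 4-(benzyloxy)benzoate | COc1cc2oc(-c3ccc(OCc4ccccc4)cc3)cc(=O)c2c(OC)c1OC(=O)c1ccc(OCc2ccccc2)cc1
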